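**Retrosynthetic overview**
1. Target 13 ← desilylation of 12 ← selective acetylation of the secondary C1′–OH of diol 11.
2. 11 ← syn-dihydroxylation of the exocyclic E-alkene of cross-conjugated dienone 10, anti to the C4 silyloxy group (sets C5 and C1′ together).
3. 10 ← dehydration of aldol 8 ← key intermolecular aldol of the lithium dienolate of (S)-4-silyloxycyclopentenone 4 with pentadecanal 6 (C5–C1′ bond).
4. 4 ← silylation, methanolysis and oxidation of commercial (1S,4R)-cis-4-acetoxycyclopent-2-en-1-ol 1; 6 ← oxidation of pentadecan-1-ol 5.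
5. Ring order: the only ring (the cyclopentene) comes in with 1; no ring is formed in the route.

Assumption: ring locants are C1 (C=O), C2=C3, C4 (CHOH), C5 (quaternary carbinol), and C1′ is the acetoxy-bearing side-chain carbon; in this numbering the target is (4R,5R,1′S), a trans-4,5-diol with the side chain cis to the C4 hydroxyl.

**Step 1**
Reactants: 1 (1S,4R)-cis-4-acetoxycyclopent-2-en-1-ol
Product: 2 (1R,4S)-4-[(tert-butyldimethylsilyl)oxy]cyclopent-2-en-1-yl acetate
Conditions: TBSCl, imidazole, DMF, 0 °C to rt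
Reagents that add atoms: tert-butyldimethylsilyl chloride, CC(C)(C)[Si](C)(C)Cl
Why: Imidazole-promoted silyl ether formation on the only free hydroxyl; the acetate is inert and no stereocentre is touched.

**Step 2**
Reactants: 2 (1R,4S)-4-[(tert-butyldimethylsilyl)oxy]cyclopent-2-en-1-yl acetate
Product: 3 (1R,4S)-4-[(tert-butyldimethylsilyl)oxy]cyclopent-2-en-1-ol
Conditions: K2CO3 (0.2 equiv), MeOH, 0 °C to rt
Reagents that add atoms: none
Why: Carbonate-catalysed transesterification removes the acetate while the silyl ether is stable to mild base, and no stereocentre is touched.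

**Step 3**
Reactants: 3 (1R,4S)-4-[(tert-butyldimethylsilyl)oxy]cyclopent-2-en-1-ol
Product: 4 (4S)-4-[(tert-butyldimethylsilyl)oxy]cyclopent-2-en-1-one
Conditions: Dess–Martin periodinane (1.2 equiv), CH2Cl2, 0 °C to rt
Reagents that add atoms: none
Why: Dess–Martin oxidation of the allylic alcohol is near-neutral, so the base-sensitive β-silyloxy enone neither eliminates nor racemises and the silyloxy-bearing centre is kept.

**Step 4**
Reactants: 5 pentadecan-1-ol
Product: 6 pentadecanal
Conditions: PhI(OAc)2 (1.1 equiv), TEMPO (2,2,6,6-tetramethylpiperidin-1-oxyl, 10 mol %), CH2Cl2, rt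
Reagents that add atoms: none
Why: Oxoammonium-mediated (TEMPO) oxidation stops cleanly at the aldehyde, which is used fresh.

**Step 5**
Reactants: 4 (4S)-4-[(tert-butyldimethylsilyl)oxy]cyclopent-2-en-1-one; 6 pentadecanal
Product: 8 (4R,5S)-4-[(tert-butyldimethylsilyl)oxy]-5-(1-hydroxypentadecyl)cyclopent-2-en-1-one, via lithium dienolate 7 (not isolated)
Conditions: LiN(iPr)2 (1.1 equiv), THF, −78 °C, 4 added slowly, 30 min; then 6 (1.2 equiv), −78 °C, 30 min; AcOH quench at −78 °C
Reagents that add atoms: LiN(iPr)2, [Li+].CC(C)[N-]C(C)C (its lithium is in 7 only)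
Why: Kinetic α′-deprotonation gives the cross-conjugated lithium dienolate, which undergoes the key intermolecular aldol addition anti to the C4 silyloxy group (C5 trans to OTBS, C1′ as an epimer mixture, both centres erased in step 6), with the low temperature suppressing loss of silanolate.

**Step 6**
Reactants: 8 (4R,5S)-4-[(tert-butyldimethylsilyl)oxy]-5-(1-hydroxypentadecyl)cyclopent-2-en-1-one
Product: 10 (4R,5E)-4-[(tert-butyldimethylsilyl)oxy]-5-pentadecylidenecyclopent-2-en-1-one, via mesylate 9 (not isolated)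
Conditions: MsCl, Et3N, CH2Cl2, 0 °C; then DBU (1,8-diazabicyclo[5.4.0]undec-7-ene, 1.2 equiv), 0 °C, 30 min
Reagents that add atoms: methanesulfonyl chloride, CS(=O)(=O)Cl (its atoms are in 9 only)
Why: Mesylation and E1cB elimination complete the aldol condensation and give the thermodynamically preferred E-alkylidene (chain anti to the carbonyl) from either C1′ epimer.

**Step 7**
Reactants: 10 (4R,5E)-4-[(tert-butyldimethylsilyl)oxy]-5-pentadecylidenecyclopent-2-en-1-one
Product: 11 (4R,5S)-4-[(tert-butyldimethylsilyl)oxy]-5-hydroxy-5-[(1S)-1-hydroxypentadecyl]cyclopent-2-en-1-one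
Conditions: OsO4 (5 mol %), N-methylmorpholine N-oxide (1.2 equiv), acetone/H2O 8:1, 0 °C to rt; Na2SO3 quench
Reagents that add atoms: osmium tetroxide, O=[Os](=O)(=O)=O; N-methylmorpholine N-oxide, C[N+]1([O-])CCOCC1; water, O
Why: Upjohn syn-dihydroxylation attacks the more electron-rich trisubstituted exocyclic alkene from the face opposite the C4 silyloxy group, so suprafacial addition to the E-alkene sets the tertiary C5 hydroxyl trans to OTBS and C1′ as S in one event.

**Step 8**
Reactants: 11 (4R,5S)-4-[(tert-butyldimethylsilyl)oxy]-5-hydroxy-5-[(1S)-1-hydroxypentadecyl]cyclopent-2-en-1-one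
Product: 12 (1S)-1-[(1S,5R)-5-[(tert-butyldimethylsilyl)oxy]-1-hydroxy-2-oxocyclopent-3-en-1-yl]pentadecyl acetate
Conditions: Ac2O (1.3 equiv), pyridine, 4-(dimethylamino)pyridine (5 mol %), CH2Cl2, 0 °C
Reagents that add atoms: acetic anhydride, CC(=O)OC(C)=O
Why: Nucleophile-catalysed acylation takes the secondary C1′ hydroxyl only, because the tertiary C5 hydroxyl is far less reactive and C4 is still silylated.

**Step 9**
Reactants: 12 (1S)-1-[(1S,5R)-5-[(tert-butyldimethylsilyl)oxy]-1-hydroxy-2-oxocyclopent-3-en-1-yl]pentadecyl acetate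
Product: 13 (1S)-1-[(1R,5R)-1,5-dihydroxy-2-oxocyclopent-3-en-1-yl]pentadecyl acetate
Conditions: aq. HF (48 %), MeCN, 0 °C to rt
Reagents that add atoms: none
Why: Acidic fluoride desilylation cleaves the secondary silyl ether without the basic conditions that would cause acetyl migration, retro-aldol or elimination, so all three stereocentres are kept.

**Compound list**
1 | (1S,4R)-cis-4-acetoxycyclopent-2-en-1-ol | CC(=O)O[C@H]1C=C[C@@H](O)C1 | starting material
2 | (1R,4S)-4-[(tert-butyldimethylsilyl)oxy]cyclopent-2-en-1-yl acetate | CC(=O)O[C@H]1C=C[C@@H](O[Si](C)(C)C(C)(C)C)C1 | intermediate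
3 | (1R,4S)-4-[(tert-butyldimethylsilyl)oxy]cyclopent-2-en-1-ol | O[C@H]1C=C[C@@H](O[Si](C)(C)C(C)(C)C)C1 | intermediate
4 | (4S)-4-[(tert-butyldimethylsilyl)oxy]cyclopent-2-en-1-one | O=C1C=C[C@@H](O[Si](C)(C)C(C)(C)C)C1 | intermediate
5 | pentadecan-1-ol | CCCCCCCCCCCCCCCO | starting material
6 | pentadecanal | CCCCCCCCCCCCCCC=O | intermediate
7 | lithium (3R)-3-[(tert-butyldimethylsilyl)oxy]cyclopenta-1,4-dien-1-olate (lithium dienolate of 4) | [Li+].[O-]C1=C[C@H](O[Si](C)(C)C(C)(C)C)C=C1 | intermediate (not isolated)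
8 | (4R,5S)-4-[(tert-butyldimethylsilyl)oxy]-5-(1-hydroxypentadecyl)cyclopent-2-en-1-one; C1′ epimer mixture, left unassigned in the SMILES because the centre is removed in step 6 | O=C1C=C[C@@H](O[Si](C)(C)C(C)(C)C)[C@@H]1C(O)CCCCCCCCCCCCCC | intermediate
9 | 1-[(1R,5R)-5-[(tert-butyldimethylsilyl)oxy]-2-oxocyclopent-3-en-1-yl]pentadecyl methanesulfonate; C1′ epimer mixture as in 8 | O=C1C=C[C@@H](O[Si](C)(C)C(C)(C)C)[C@@H]1C(OS(C)(=O)=O)CCCCCCCCCCCCCC | intermediate (not isolated)
10 | (4R,5E)-4-[(tert-butyldimethylsilyl)oxy]-5-pentadecylidenecyclopent-2-en-1-one | CCCCCCCCCCCCCC/C=C1/C(=O)C=C[C@H]1O[Si](C)(C)C(C)(C)C | intermediate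
11 | (4R,5S)-4-[(tert-butyldimethylsilyl)oxy]-5-hydroxy-5-[(1S)-1-hydroxypentadecyl]cyclopent-2-en-1-one | CCCCCCCCCCCCCC[C@H](O)[C@@]1(O)C(=O)C=C[C@H]1O[Si](C)(C)C(C)(C)C | intermediate
12 | (1S)-1-[(1S,5R)-5-[(tert-butyldimethylsilyl)oxy]-1-hydroxy-2-oxocyclopent-3-en-1-yl]pentadecyl acetate | CCCCCCCCCCCCCC[C@H](OC(C)=O)[C@@]1(O)C(=O)C=C[C@H]1O[Si](C)(C)C(C)(C)C | intermediate
13 | (1S)-1-[(1R,5R)-1,5-dihydroxy-2-oxocyclopent-3-en-1-yl]pentadecyl acetate, i.e. (4R,5R)-5-[(1S)-1-acetoxypentadecyl]-4,5-dihydroxycyclopent-2-en-1-one (CNP0263753.4) | CCCCCCCCCCCCCC[C@H](OC(C)=O)[C@@]1(O)C(=O)C=C[C@H]1O | target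

The descriptor changes at C4 (S in 4, R from 8 on) and at C5 (S in 11 and 12, R in 13) come only from changed substituent priorities; the spatial arrangement is unchanged.

**Step count**
Total steps: 9. Longest linear sequence: 8 steps (1 → 2 → 3 → 4 → 8 → 10 → 11 → 12 → 13); step 4 is a one-step side branch.

**Three steps most likely to fail**

Step 5. The dienolate carries a β-silyloxy group, so the risks are loss of silanolate, proton transfer to the enolisable aldehyde and retro-aldol. The fallback sets out from 4 and comes back at 8, and replaces the lithium enolate by a boron-mediated aldol. Soft enolisation of 4 with Bu2BOTf and iPr2NEt in CH2Cl2 at −78 °C gives the dibutylboron dienolate F1 with no strong base present. Aldehyde 6 is then added and reacts through a closed six-membered transition state, again anti to the silyloxy group, to the boron aldolate F2. A non-oxidative work-up (MeOH, pH 7 buffer) frees 8, which re-enters at step 6.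

Step 6. The alkene geometry decides the C1′ configuration in step 7, and the dienone is sensitive to prolonged base. The fallback sets out from 8 and comes back at 10. The same dehydration is run with the shortest possible base contact, the isomers are separated, and the (Z)-dienone F3 is treated with I2 (5 mol %) in CH2Cl2 under visible light at rt. Reversible iodine-atom addition equilibrates it to the more stable E isomer 10, so the geometry is fixed under thermodynamic control in a separate operation and all material is funnelled into 10.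

Step 7. OsO4 may also attack the ring enone alkene, and the electron-poor alkene reacts slowly. The fallback sets out from 10 and comes back at 11, and masks the ring enone first. PhSH (1.05 equiv) with catalytic Et3N in CH2Cl2 at 0 °C adds to the less hindered endocyclic enone, trans to the silyloxy group, to give the β-sulfanyl ketone F4, in which only the exocyclic alkene is left. OsO4 (5 mol %) with excess N-methylmorpholine N-oxide (3.5 equiv) then dihydroxylates that alkene anti to the silyloxy group and takes the sulfide to the sulfone in the same pot, giving the sulfone diol F5. Et3N in CH2Cl2 at 0 °C expels benzenesulfinate by E1cB elimination and restores the enone, giving 11.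

**Further compounds**
F1 | step 5 | dibutyl{[(3R)-3-[(tert-butyldimethylsilyl)oxy]cyclopenta-1,4-dien-1-yl]oxy}borane (dibutylboron dienolate) | CCCCB(CCCC)OC1=C[C@H](O[Si](C)(C)C(C)(C)C)C=C1
F2 | step 5 | (4R,5S)-4-[(tert-butyldimethylsilyl)oxy]-5-{1-[(dibutylboranyl)oxy]pentadecyl}cyclopent-2-en-1-one (boron aldolate, C1′ unassigned as in 8) | O=C1C=C[C@@H](O[Si](C)(C)C(C)(C)C)[C@@H]1C(OB(CCCC)CCCC)CCCCCCCCCCCCCC
F3 | step 6 | (4R,5Z)-4-[(tert-butyldimethylsilyl)oxy]-5-pentadecylidenecyclopent-2-en-1-one ((Z)-dienone) | CCCCCCCCCCCCCC\C=C1/C(=O)C=C[C@H]1O[Si](C)(C)C(C)(C)C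
F4 | step 7 | (2E,3S,4S)-3-[(tert-butyldimethylsilyl)oxy]-2-pentadecylidene-4-(phenylsulfanyl)cyclopentan-1-one (β-sulfanyl ketone) | CCCCCCCCCCCCCC/C=C1/C(=O)C[C@H](Sc2ccccc2)[C@H]1O[Si](C)(C)C(C)(C)C
F5 | step 7 | (2S,3S,4S)-3-[(tert-butyldimethylsilyl)oxy]-2-hydroxy-2-[(1S)-1-hydroxypentadecyl]-4-(phenylsulfonyl)cyclopentan-1-one (sulfone diol) | CCCCCCCCCCCCCC[C@H](O)[C@@]1(O)C(=O)C[C@H](S(=O)(=O)c2ccccc2)[C@H]1O[Si](C)(C)C(C)(C)C
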